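0.418 M of Z is already read in the north-west run at 0.833 h, more than the 200 mM of D a solution holds at saturation. If each Z takes up one D, then D must keep crossing from the gas into the liquid during that run.

- north-west: L 1.9 M; D 200 mM (held); run made earlier
- flask: L 2.9 M; D 200 mM (held); time 40 h

north-west run (percent of the L charged)

| time / h | Z / % |
|---|---|
| 0.833 | 22 |
| 2.00 | 28 |
| 4.00 | 21 |
| 10.0 | 10 |
| 20.0 | 10 |
| 50.0 | 10 |

(scatter of a reading: 1.5 percentage points)

- the analysis behind the earlier runs scatters by 1.5 percentage points, standard deviation
- at the start none of D is in solution

1. the moment within 40 h at which there is most Z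
2. the amount of Z, in percent of the L charged, at that time

I reckon the 2.9 M flask two ways. The first keeps the north-west curve in percent, which puts the peak at the reading of 2.00 h with 28%.

The second assumes that the uptake of D is the rate-limiting step, so a fixed molar feed F lasts in proportion to the charge. The north-west charge over its peak time reads F = 0.950 M h⁻¹, which puts the peak of the flask at 3.05 h. The north-west readings of Z level off on a plateau at 10% of the charge. I assume that while the feed lasts, Z stands above that plateau by a molar amount that does not grow with the charge. This gives X = 0.342 M, the standing excess, the molar Z above the plateau at the peak. If the flask has the same plateau in percent, that means 21.8% for it.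

The two ways part. I judge that the first cheats, since the saturation of D is the same in both flasks, and I commit to the second.

The forecast gives 1.8 h and 28%, near my first way but by its own reckoning: “If the steps are first order in L, the percent profile is unchanged at 2.9 M”.

The flask peaks at 3.07 h with 23.3%, against my 3.05 h and 21.8%.

    L + Z → E (k = 0.00354 M⁻¹ min⁻¹)
    D ⇌ J, rate k2*(csat - [J]) (kL = 0.0754 min⁻¹)
    Z ⇌ G (K = 5.50, k = 0.0111 min⁻¹)
    L + J ⇌ Z (K = 100 M⁻¹, k = 0.165 M⁻¹ min⁻¹)

Above its own end value of 9.76%, the peak of the flask stands 0.393 M in molar terms, against X of 0.342 M. The neighbour flask, charged with 1.7 M of L, ends with Z at 11.8% after 40.0 h. Adding X over that charge gives 31.9%, and the peak of the neighbour is 32.2%.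

The runs come from a simulation on assumed constants.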